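**Retrosynthetic overview** (hydroazulene numbering of the target: C1/C2 = CH2 of the five-membered ring, C3 = carbinol, C3a/C8a = ring fusion, C4 = aroyloxy carbon, C6 = methyl-bearing alkene carbon, C8 = isovaleryloxy carbon)
1. Target ⇒ diol ketone 21 by late operations: C4 aroylation, C6=C7 and C6-methyl installation, C8 reduction, C8 acylation, phenol release.
2. 21 ⇒ bicyclic epoxy ketone 17: C3a–H and C4–OH come from a C3a=C4 silyl enol ether (protonation, then C3-OH-directed reduction); C3–OH comes from an oxirane.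
3. Key disconnection C1–C8a: intramolecular α-alkylation of the extended enolate (C8–C8a–C3a–C4) of cycloheptenone 15 by a primary tosylate held on a cis-2,3-epoxide; this closes the five-membered ring onto the existing seven-membered ring.
4. Enabling feature: the C8 oxygen, carried as a ketone, makes the methyl-bearing C8a the α-carbon of a dienolate while C3a stays sp2 (no ring fusion is committed during closure); the C3 tertiary alcohol, 1,3 to C8a in the five-membered ring, is carried as the oxirane that tethers C1 and relays chirality.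
5. 15 ⇒ Stork–Danheiser union of a 7-silyloxy vinylogous ester (from cycloheptane-1,3-dione) with a (Z)-alkenyllithium (from 4-methylpent-2-yn-1-ol); the only asymmetric event is a Sharpless epoxidation. Ring order: seven-membered ring bought, five-membered ring made in step 10.

Key step: step 10

Remark: bicyclic intermediates keep the target numbering even where a ketone would claim a lower locant; α is the face of the C8a methyl, β the opposite face; the silyloxy carbon of 5–15 (later C4) is carried as both epimers because step 10 makes it planar.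

**Step 1**
Reactants: 1 cycloheptane-1,3-dione
Product: 2 2-methylcycloheptane-1,3-dione
Conditions: MeI, K2CO3, acetone, reflux
Reagents that add atoms: iodomethane, CI
Why: C-alkylation of the 1,3-diketone enolate by a soft methyl electrophile, favoured over O-methylation because the seven-membered dione is mostly diketo.

**Step 2**
Reactants: 2 2-methylcycloheptane-1,3-dione
Product: 3 2-methyl-3-(2-methylpropoxy)cyclohept-2-en-1-one
Conditions: i-BuOH, TsOH·H2O (cat.), toluene, reflux, Dean–Stark trap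
Reagents that add atoms: 2-methylpropan-1-ol, CC(C)CO
Why: acid-catalysed condensation of the symmetrical dione to its vinylogous ester, driven by azeotropic removal of water.

**Step 3**
Reactants: 3 2-methyl-3-(2-methylpropoxy)cyclohept-2-en-1-one
Product: 5 (±)-7-hydroxy-2-methyl-3-(2-methylpropoxy)cyclohept-2-en-1-one, via potassium enolate 4 (not isolated)
Conditions: KN(SiMe3)2, THF, −78 °C; then 2-(phenylsulfonyl)-3-phenyloxaziridine, −78 °C; AcOH quench
Reagents that add atoms: 2-(phenylsulfonyl)-3-phenyloxaziridine, O=S(=O)(N1OC1c1ccccc1)c1ccccc1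
Why: kinetic α'-deprotonation of the vinylogous ester at C7 and enolate hydroxylation by the N-sulfonyloxaziridine; the new stereocentre is racemic and is erased in step 10.

**Step 4**
Reactants: 5 (±)-7-hydroxy-2-methyl-3-(2-methylpropoxy)cyclohept-2-en-1-one
Product: 6 (±)-2-methyl-3-(2-methylpropoxy)-7-{[tri(propan-2-yl)silyl]oxy}cyclohept-2-en-1-one
Conditions: i-Pr3SiOTf, 2,6-lutidine, CH2Cl2, 0 °C
Reagents that add atoms: tri(propan-2-yl)silyl trifluoromethanesulfonate, CC(C)[Si](C(C)C)(C(C)C)OS(=O)(=O)C(F)(F)F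
Why: silylation of the secondary α-hydroxy ketone gives a bulky, acid- and base-stable ether that later acts as the A(1,3) control element and as a robust silyl enol ether.

**Step 5**
Reactants: 7 4-methylpent-2-yn-1-ol
Product: 9 (2Z)-3-iodo-4-methylpent-2-en-1-ol, via cyclic alkenylalanate 8 (not isolated)
Conditions: NaAlH2(OCH2CH2OMe)2, THF, 0 °C → rt; then I2, THF, −78 → 0 °C
Reagents that add atoms: iodine, II
Why: hydroxyl-directed trans-hydroalumination of the propargylic alcohol (hydride to C2, aluminium to C3 in a five-membered alanate) and iodinolysis with retention give the (Z)-3-iodoallylic alcohol.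

**Step 6**
Reactants: 9 (2Z)-3-iodo-4-methylpent-2-en-1-ol
Product: 10 triethyl{[(2Z)-3-iodo-4-methylpent-2-en-1-yl]oxy}silane
Conditions: Et3SiCl, imidazole, CH2Cl2, 0 °C
Reagents that add atoms: chlorotriethylsilane, CC[Si](Cl)(CC)CC
Why: silyl protection of the primary alcohol allows the halogen–lithium exchange, and the ether is removed again by the acid of step 7.

**Step 7**
Reactants: 10 triethyl{[(2Z)-3-iodo-4-methylpent-2-en-1-yl]oxy}silane; 6 (±)-2-methyl-3-(2-methylpropoxy)-7-{[tri(propan-2-yl)silyl]oxy}cyclohept-2-en-1-one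
Product: 13 (±)-3-[(2Z)-1-hydroxy-4-methylpent-2-en-3-yl]-2-methyl-4-{[tri(propan-2-yl)silyl]oxy}cyclohept-2-en-1-one, via alkenyllithium 11 (not isolated), via lithium alkoxide adduct 12 (not isolated)
Conditions: t-BuLi (2 equiv), Et2O, −78 °C; then 6, THF, −78 → 0 °C; then 1 M HCl, THF, 0 °C → rt
Reagents that add atoms: water, O
Why: iodine–lithium exchange with retention, 1,2-addition to the vinylogous ester carbonyl and acid hydrolysis with loss of water (Stork–Danheiser alkylative enone transposition) give the 3-alkenyl enone, the acid also cleaving the triethylsilyl ether.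

**Step 8**
Reactants: 13 (±)-3-[(2Z)-1-hydroxy-4-methylpent-2-en-3-yl]-2-methyl-4-{[tri(propan-2-yl)silyl]oxy}cyclohept-2-en-1-one
Product: 14 3-[(2S,3R)-3-(hydroxymethyl)-2-(propan-2-yl)oxiran-2-yl]-2-methyl-4-{[tri(propan-2-yl)silyl]oxy}cyclohept-2-en-1-one (both C4 epimers)
Conditions: Ti(OiPr)4, D-(−)-diethyl tartrate, t-BuOOH, 4 Å MS, CH2Cl2, −20 °C
Reagents that add atoms: tert-butyl hydroperoxide, CC(C)(C)OO
Why: Sharpless asymmetric epoxidation of the (Z)-trisubstituted allylic alcohol, in which the D-(−)-tartrate complex delivers oxygen to the face that gives the (2S,3R)-oxirane under reagent control while the electron-poor enone alkene is untouched.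

**Step 9**
Reactants: 14 3-[(2S,3R)-3-(hydroxymethyl)-2-(propan-2-yl)oxiran-2-yl]-2-methyl-4-{[tri(propan-2-yl)silyl]oxy}cyclohept-2-en-1-one
Product: 15 [(2R,3S)-3-(2-methyl-3-oxo-7-{[tri(propan-2-yl)silyl]oxy}cyclohept-1-en-1-yl)-3-(propan-2-yl)oxiran-2-yl]methyl 4-methylbenzenesulfonate (both C7 epimers)
Conditions: TsCl, Et3N, DMAP (cat.), CH2Cl2, 0 °C
Reagents that add atoms: 4-methylbenzenesulfonyl chloride, Cc1ccc(cc1)S(Cl)(=O)=O
Why: sulfonylation of the primary alcohol turns the future C1 into an SN2 electrophile activated by the adjacent oxirane.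

**Step 10**
Reactants: 15 [(2R,3S)-3-(2-methyl-3-oxo-7-{[tri(propan-2-yl)silyl]oxy}cyclohept-1-en-1-yl)-3-(propan-2-yl)oxiran-2-yl]methyl 4-methylbenzenesulfonate
Product: 17 (2R,3S,8aS)-2,3-epoxy-8a-methyl-3-(propan-2-yl)-4-{[tri(propan-2-yl)silyl]oxy}-1,2,3,5,6,7,8,8a-octahydroazulen-8-one, via potassium dienolate 16 (not isolated)
Conditions: KOtBu, t-BuOH–THF, 0 °C → rt
Reagents that add atoms: none
Why: KOtBu equilibrates the enolates of 15, and the extended dienolate 16, formed by removal of the γ-hydrogen at C4, displaces the primary tosylate at C1 through its α-carbon C8a in an SN2 reaction. The closest known reaction type is the deconjugative α-alkylation of enone-derived extended enolates, run here intramolecularly on a 2,3-epoxy sulfonate as in enolate alkylations with glycidyl sulfonates. One ring is closed, the five-membered ring C8a–C1–C2–C3–C3a, in a 5-(enolexo)-exo-tet mode; the seven-membered ring is already in place. The only new stereocentre, quaternary C8a, is controlled by the (2S,3R)-oxirane: its cis geometry keeps C3a, C3, C2 and C1 coplanar, so C1 can reach a face of the dienolate only with the isopropyl group either turned out of the dienolate plane or lying in that plane against the C4 silyloxy group (A(1,3) strain), and the first arrangement should put the oxirane oxygen syn to C8 and the isopropyl group syn to the C8a methyl. The step needs α- (C8a) over γ- (C4) and over O-alkylation, secured by the larger α coefficient of the dienolate, by the fully substituted, silyloxy-shielded C4 and by the enolate oxygen lying anti to the side chain across C8=C8a; the cross-conjugated C7 enolate is unproductive because C7 cannot reach C1. Because C3a stays sp2 during closure, no ring-fusion stereocentre is committed and the trans fusion can be set afterwards (step 13).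

**Step 11**
Reactants: 17 (2R,3S,8aS)-2,3-epoxy-8a-methyl-3-(propan-2-yl)-4-{[tri(propan-2-yl)silyl]oxy}-1,2,3,5,6,7,8,8a-octahydroazulen-8-one
Product: 18 (3S,8aS)-8a-methyl-3-(propan-2-yl)-4-{[tri(propan-2-yl)silyl]oxy}-1,2,3,5,6,7,8,8a-octahydroazulene-3,8-diol (both C8 epimers)
Conditions: LiEt3BH, THF, 0 °C → rt; aqueous NH4Cl
Reagents that add atoms: none
Why: SN2 hydride opening of the trisubstituted oxirane at its secondary carbon C2 leaves the C3–O bond and its configuration intact (tertiary alcohol), while the C8 ketone is reduced without selectivity, which does not matter because it is re-oxidised in step 12.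

**Step 12**
Reactants: 18 (3S,8aS)-8a-methyl-3-(propan-2-yl)-4-{[tri(propan-2-yl)silyl]oxy}-1,2,3,5,6,7,8,8a-octahydroazulene-3,8-diol
Product: 19 (3S,8aS)-3-hydroxy-8a-methyl-3-(propan-2-yl)-4-{[tri(propan-2-yl)silyl]oxy}-1,2,3,5,6,7,8,8a-octahydroazulen-8-one
Conditions: Dess–Martin periodinane, NaHCO3, CH2Cl2, 0 °C → rt
Reagents that add atoms: none
Why: Dess–Martin oxidation of the only secondary alcohol returns the C8 ketone, the tertiary alcohol and the buffered silyl enol ether being inert.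

**Step 13**
Reactants: 19 (3S,8aS)-3-hydroxy-8a-methyl-3-(propan-2-yl)-4-{[tri(propan-2-yl)silyl]oxy}-1,2,3,5,6,7,8,8a-octahydroazulen-8-one
Product: 20 (3S,3aR,8aS)-3-hydroxy-8a-methyl-3-(propan-2-yl)decahydroazulene-4,8-dione
Conditions: Bu4NF, AcOH, THF, −20 → 0 °C
Reagents that add atoms: none
Why: fluoride cleavage of the silyl enol ether and kinetic C-protonation at C3a from the β face, opposite the C8a methyl and the C3 isopropyl group and on the side of the C3 hydroxyl, should set the trans ring fusion, the acetic acid buffer suppressing epimerisation and retro-aldol cleavage.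

**Step 14**
Reactants: 20 (3S,3aR,8aS)-3-hydroxy-8a-methyl-3-(propan-2-yl)decahydroazulene-4,8-dione
Product: 21 (3S,3aS,4R,8aS)-3,4-dihydroxy-8a-methyl-3-(propan-2-yl)decahydroazulen-8-one
Conditions: Me4NBH(OAc)3, MeCN–AcOH, −30 °C
Reagents that add atoms: none
Why: Evans–Saksena hydroxyl-directed reduction, in which the C3 alkoxyborohydride delivers hydride intramolecularly to the β face of the C4 ketone (anti 1,3-diol, C4–OH α) and the C8 ketone, lacking a β-hydroxyl, is not reduced.

**Step 15**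
Reactants: 21 (3S,3aS,4R,8aS)-3,4-dihydroxy-8a-methyl-3-(propan-2-yl)decahydroazulen-8-one; 22 4-[(tert-butyldimethylsilyl)oxy]benzoic acid
Product: 23 (3S,3aS,4R,8aS)-3-hydroxy-8a-methyl-8-oxo-3-(propan-2-yl)decahydroazulen-4-yl 4-[(tert-butyldimethylsilyl)oxy]benzoate
Conditions: DCC, DMAP, CH2Cl2, rt
Reagents that add atoms: none
Why: Steglich esterification of the secondary C4 alcohol, the tertiary C3 alcohol being too hindered to acylate.

**Step 16**
Reactants: 23 (3S,3aS,4R,8aS)-3-hydroxy-8a-methyl-8-oxo-3-(propan-2-yl)decahydroazulen-4-yl 4-[(tert-butyldimethylsilyl)oxy]benzoate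
Product: 24 (3S,3aS,4R,8aS)-3-hydroxy-8a-methyl-8-oxo-3-(propan-2-yl)-1,2,3,3a,4,5,8,8a-octahydroazulen-4-yl 4-[(tert-butyldimethylsilyl)oxy]benzoate
Conditions: IBX, DMSO–toluene, 70 °C
Reagents that add atoms: none
Why: IBX dehydrogenation of the ketone to the enone, regiospecific because C7 is the only enolisable position next to the quaternary C8a.

**Step 17**
Reactants: 24 (3S,3aS,4R,8aS)-3-hydroxy-8a-methyl-8-oxo-3-(propan-2-yl)-1,2,3,3a,4,5,8,8a-octahydroazulen-4-yl 4-[(tert-butyldimethylsilyl)oxy]benzoate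
Product: 26 (3S,3aS,4R,8aS)-3-hydroxy-6,8a-dimethyl-8-oxo-3-(propan-2-yl)-1,2,3,3a,4,5,8,8a-octahydroazulen-4-yl 4-[(tert-butyldimethylsilyl)oxy]benzoate, via lithium enolate 25 (not isolated)
Conditions: Me2CuLi (from CuI and MeLi, 3 equiv), Et2O, −78 → −40 °C; then PhS(Cl)=N-t-Bu, THF, −78 °C → rt
Reagents that add atoms: lithium dimethylcuprate, [Li+].C[Cu-]C
Why: cuprate conjugate addition to the unsubstituted β-carbon C6, then dehydrogenation of the enolate in the same flask with N-tert-butylbenzenesulfinimidoyl chloride (sulfenylation at C7, syn-elimination), gives the β-methyl enone and removes the transient C6 stereocentre.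

**Step 18**
Reactants: 26 (3S,3aS,4R,8aS)-3-hydroxy-6,8a-dimethyl-8-oxo-3-(propan-2-yl)-1,2,3,3a,4,5,8,8a-octahydroazulen-4-yl 4-[(tert-butyldimethylsilyl)oxy]benzoate
Product: 27 (3S,3aS,4R,8R,8aS)-3,8-dihydroxy-6,8a-dimethyl-3-(propan-2-yl)-1,2,3,3a,4,5,8,8a-octahydroazulen-4-yl 4-[(tert-butyldimethylsilyl)oxy]benzoate
Conditions: (S)-2-methyl-CBS-oxazaborolidine (1 equiv), BH3·SMe2, THF, −40 °C; then MeOH
Reagents that add atoms: none
Why: Corey–Bakshi–Shibata reduction under reagent control, with the quaternary C8a as the large and the vinylic C7 as the small carbonyl substituent, should deliver hydride to the α face and give the 8β (8R) allylic alcohol.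

**Step 19**
Reactants: 27 (3S,3aS,4R,8R,8aS)-3,8-dihydroxy-6,8a-dimethyl-3-(propan-2-yl)-1,2,3,3a,4,5,8,8a-octahydroazulen-4-yl 4-[(tert-butyldimethylsilyl)oxy]benzoate; 28 3-methylbutanoyl chloride
Product: 29 (3S,3aS,4R,8R,8aS)-3-hydroxy-6,8a-dimethyl-8-[(3-methylbutanoyl)oxy]-3-(propan-2-yl)-1,2,3,3a,4,5,8,8a-octahydroazulen-4-yl 4-[(tert-butyldimethylsilyl)oxy]benzoate
Conditions: pyridine, DMAP, CH2Cl2, 0 °C → rt
Reagents that add atoms: none
Why: DMAP-catalysed acylation of the secondary allylic alcohol, the tertiary C3 alcohol staying free.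

**Step 20**
Reactants: 29 (3S,3aS,4R,8R,8aS)-3-hydroxy-6,8a-dimethyl-8-[(3-methylbutanoyl)oxy]-3-(propan-2-yl)-1,2,3,3a,4,5,8,8a-octahydroazulen-4-yl 4-[(tert-butyldimethylsilyl)oxy]benzoate
Product: 30 (3S,3aS,4R,8R,8aS)-3-hydroxy-6,8a-dimethyl-8-[(3-methylbutanoyl)oxy]-3-(propan-2-yl)-1,2,3,3a,4,5,8,8a-octahydroazulen-4-yl 4-hydroxybenzoate
Conditions: Bu4NF, AcOH, THF, 0 °C
Reagents that add atoms: none
Why: fluoride cleavage of the aryl silyl ether, buffered so that neither ester is cleaved nor migrates to the C3 hydroxyl.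

**Compound list**
1 | cycloheptane-1,3-dione | O=C1CCCCC(=O)C1 | starting material
2 | 2-methylcycloheptane-1,3-dione | CC1C(=O)CCCCC1=O | intermediate
3 | 2-methyl-3-(2-methylpropoxy)cyclohept-2-en-1-one | CC1=C(OCC(C)C)CCCCC1=O | intermediate
4 | potassium 7-methyl-6-(2-methylpropoxy)cyclohepta-1,6-dien-1-olate (α'-enolate of 3) | CC1=C(OCC(C)C)CCCC=C1O[K] | intermediate
5 | (±)-7-hydroxy-2-methyl-3-(2-methylpropoxy)cyclohept-2-en-1-one | CC1=C(OCC(C)C)CCCC(O)C1=O | intermediate
6 | (±)-2-methyl-3-(2-methylpropoxy)-7-{[tri(propan-2-yl)silyl]oxy}cyclohept-2-en-1-one | CC1=C(OCC(C)C)CCCC(O[Si](C(C)C)(C(C)C)C(C)C)C1=O | intermediate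
7 | 4-methylpent-2-yn-1-ol | CC(C)C#CCO | starting material
8 | sodium 2,2-bis(2-methoxyethoxy)-3-(propan-2-yl)-2,5-dihydro-1,2-oxaluminol-2-uide (cyclic alkenylalanate) | [Na+].COCCO[Al-]1(OCCOC)OCC=C1C(C)C | intermediate
9 | (2Z)-3-iodo-4-methylpent-2-en-1-ol | OC/C=C(\I)C(C)C | intermediate
10 | triethyl{[(2Z)-3-iodo-4-methylpent-2-en-1-yl]oxy}silane | CC[Si](CC)(CC)OC/C=C(\I)C(C)C | intermediate
11 | [(2E)-4-methyl-1-(triethylsilyloxy)pent-2-en-3-yl]lithium (Li cis to CH2OSiEt3) | CC[Si](CC)(CC)OC/C=C(\[Li])C(C)C | intermediate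
12 | lithium (±)-2-methyl-3-(2-methylpropoxy)-1-[(2Z)-4-methyl-1-(triethylsilyloxy)pent-2-en-3-yl]-7-{[tri(propan-2-yl)silyl]oxy}cyclohept-2-en-1-olate | [Li]OC1(/C(C(C)C)=C\CO[Si](CC)(CC)CC)C(C)=C(OCC(C)C)CCCC1O[Si](C(C)C)(C(C)C)C(C)C | intermediate
13 | (±)-3-[(2Z)-1-hydroxy-4-methylpent-2-en-3-yl]-2-methyl-4-{[tri(propan-2-yl)silyl]oxy}cyclohept-2-en-1-one | O=C1CCCC(O[Si](C(C)C)(C(C)C)C(C)C)C(/C(C(C)C)=C\CO)=C1C | intermediate
14 | 3-[(2S,3R)-3-(hydroxymethyl)-2-(propan-2-yl)oxiran-2-yl]-2-methyl-4-{[tri(propan-2-yl)silyl]oxy}cyclohept-2-en-1-one (both C4 epimers) | O=C1CCCC(O[Si](C(C)C)(C(C)C)C(C)C)C([C@]2(C(C)C)O[C@@H]2CO)=C1C | intermediate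
15 | [(2R,3S)-3-(2-methyl-3-oxo-7-{[tri(propan-2-yl)silyl]oxy}cyclohept-1-en-1-yl)-3-(propan-2-yl)oxiran-2-yl]methyl 4-methylbenzenesulfonate (both C7 epimers) | O=C1CCCC(O[Si](C(C)C)(C(C)C)C(C)C)C([C@]2(C(C)C)O[C@@H]2COS(=O)(=O)c2ccc(C)cc2)=C1C | intermediate
16 | potassium 2-methyl-3-[(2S,3R)-2-(propan-2-yl)-3-(tosyloxymethyl)oxiran-2-yl]-4-{[tri(propan-2-yl)silyl]oxy}cyclohepta-1,3-dien-1-olate (extended enolate of 15) | [K]OC1=C(C)C([C@]2(C(C)C)O[C@@H]2COS(=O)(=O)c2ccc(C)cc2)=C(O[Si](C(C)C)(C(C)C)C(C)C)CCC1 | intermediate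
17 | (2R,3S,8aS)-2,3-epoxy-8a-methyl-3-(propan-2-yl)-4-{[tri(propan-2-yl)silyl]oxy}-1,2,3,5,6,7,8,8a-octahydroazulen-8-one (oxirane on the β face, syn to C8) | C1CC(=O)[C@@]2(C)C[C@H]3O[C@@]3(C(C)C)C2=C(O[Si](C(C)C)(C(C)C)C(C)C)C1 | intermediate
18 | (3S,8aS)-8a-methyl-3-(propan-2-yl)-4-{[tri(propan-2-yl)silyl]oxy}-1,2,3,5,6,7,8,8a-octahydroazulene-3,8-diol (both C8 epimers) | C1CC(O)[C@@]2(C)CC[C@](O)(C(C)C)C2=C(O[Si](C(C)C)(C(C)C)C(C)C)C1 | intermediate
19 | (3S,8aS)-3-hydroxy-8a-methyl-3-(propan-2-yl)-4-{[tri(propan-2-yl)silyl]oxy}-1,2,3,5,6,7,8,8a-octahydroazulen-8-one | C1CC(=O)[C@@]2(C)CC[C@](O)(C(C)C)C2=C(O[Si](C(C)C)(C(C)C)C(C)C)C1 | intermediate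
20 | (3S,3aR,8aS)-3-hydroxy-8a-methyl-3-(propan-2-yl)decahydroazulene-4,8-dione (trans-fused) | C1CC(=O)[C@@]2(C)CC[C@](O)(C(C)C)[C@@H]2C(=O)C1 | intermediate
21 | (3S,3aS,4R,8aS)-3,4-dihydroxy-8a-methyl-3-(propan-2-yl)decahydroazulen-8-one | C1CC(=O)[C@@]2(C)CC[C@](O)(C(C)C)[C@@H]2[C@H](O)C1 | intermediate
22 | 4-[(tert-butyldimethylsilyl)oxy]benzoic acid | OC(=O)c1ccc(O[Si](C)(C)C(C)(C)C)cc1 | starting material
23 | (3S,3aS,4R,8aS)-3-hydroxy-8a-methyl-8-oxo-3-(propan-2-yl)decahydroazulen-4-yl 4-[(tert-butyldimethylsilyl)oxy]benzoate | C1CC(=O)[C@@]2(C)CC[C@](O)(C(C)C)[C@@H]2[C@H](OC(=O)c2ccc(O[Si](C)(C)C(C)(C)C)cc2)C1 | intermediate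
24 | (3S,3aS,4R,8aS)-3-hydroxy-8a-methyl-8-oxo-3-(propan-2-yl)-1,2,3,3a,4,5,8,8a-octahydroazulen-4-yl 4-[(tert-butyldimethylsilyl)oxy]benzoate | C1=CC(=O)[C@@]2(C)CC[C@](O)(C(C)C)[C@@H]2[C@H](OC(=O)c2ccc(O[Si](C)(C)C(C)(C)C)cc2)C1 | intermediate
25 | dilithium salt of the 6-methyl ketone: C7=C8 lithium enolate and C3 lithium alkoxide (C6 epimers) | CC1C=C(O[Li])[C@@]2(C)CC[C@](O[Li])(C(C)C)[C@@H]2[C@H](OC(=O)c2ccc(O[Si](C)(C)C(C)(C)C)cc2)C1 | intermediate
26 | (3S,3aS,4R,8aS)-3-hydroxy-6,8a-dimethyl-8-oxo-3-(propan-2-yl)-1,2,3,3a,4,5,8,8a-octahydroazulen-4-yl 4-[(tert-butyldimethylsilyl)oxy]benzoate | CC1=CC(=O)[C@@]2(C)CC[C@](O)(C(C)C)[C@@H]2[C@H](OC(=O)c2ccc(O[Si](C)(C)C(C)(C)C)cc2)C1 | intermediate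
27 | (3S,3aS,4R,8R,8aS)-3,8-dihydroxy-6,8a-dimethyl-3-(propan-2-yl)-1,2,3,3a,4,5,8,8a-octahydroazulen-4-yl 4-[(tert-butyldimethylsilyl)oxy]benzoate | CC1=C[C@@H](O)[C@@]2(C)CC[C@](O)(C(C)C)[C@@H]2[C@H](OC(=O)c2ccc(O[Si](C)(C)C(C)(C)C)cc2)C1 | intermediate
28 | 3-methylbutanoyl chloride | CC(C)CC(Cl)=O | starting material
29 | (3S,3aS,4R,8R,8aS)-3-hydroxy-6,8a-dimethyl-8-[(3-methylbutanoyl)oxy]-3-(propan-2-yl)-1,2,3,3a,4,5,8,8a-octahydroazulen-4-yl 4-[(tert-butyldimethylsilyl)oxy]benzoate | CC1=C[C@@H](OC(=O)CC(C)C)[C@@]2(C)CC[C@](O)(C(C)C)[C@@H]2[C@H](OC(=O)c2ccc(O[Si](C)(C)C(C)(C)C)cc2)C1 | intermediate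
30 | (3S,3aS,4R,8R,8aS)-3-hydroxy-6,8a-dimethyl-8-[(3-methylbutanoyl)oxy]-3-(propan-2-yl)-1,2,3,3a,4,5,8,8a-octahydroazulen-4-yl 4-hydroxybenzoate | CC1=C[C@@H](OC(=O)CC(C)C)[C@@]2(C)CC[C@](O)(C(C)C)[C@@H]2[C@H](OC(=O)c2ccc(O)cc2)C1 | target

**Totals**
Total step count: 20.
Longest linear sequence: 18 steps (steps 1–4 and 7–20, from cycloheptane-1,3-dione); steps 5 and 6 build the side-chain fragment.

**Three steps most likely to fail**

1. Step 10 (key ring closure). What may go wrong: the alkoxide base may degrade the epoxy sulfonate (attack at C1, loss of the C4 silyl group followed by β-elimination) before the slowly formed extended enolate closes, or the oxirane may give poor facial control. Fallback, setting out from 14 and returning at 20: the oxirane is taken out of the ring closure. NaAlH2(OCH2CH2OMe)2 (THF, 0 °C) opens the 2,3-epoxy alcohol at C2 by hydride delivery from the primary alkoxide and also reduces the enone carbonyl, giving the triol F1. MnO2 (CH2Cl2) re-oxidises only the allylic alcohol to the enone diol F2. TsCl/pyridine sulfonylates the primary alcohol to the hydroxy tosylate F3, and Et3SiOTf/2,6-lutidine caps the tertiary alcohol as the triethylsilyl ether F4. KOtBu (t-BuOH–THF) then closes the five-membered ring on this open-chain electrophile to the bicyclic bis-silyl ketone F5; facial control now rests on the silyloxy group rather than the isopropyl group taking the in-plane position next to the C4 silyloxy group, and is expected to be less secure. Bu4NF/AcOH removes both silyl groups with C3a protonation and gives 20, so steps 11–13 are skipped.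

2. Step 13 (trans ring fusion). What may go wrong: protonation of the enol(ate) at C3a from the α face, or later equilibration of the β-hydroxy ketone (C3a epimerisation to the cis-fused isomer, retro-aldol opening of the five-membered ring). Fallback, setting out from 19 and returning at 21: hydroxyl-directed hydrogenation of the tetrasubstituted silyl enol ether with [Ir(cod)(PCy3)(py)]PF6 and H2 (CH2Cl2), bound by the C3 hydroxyl, should add both hydrogens from the β face and give the saturated silyl ether F6 (C3a–H β, C4–OSi α) without ever forming an enolisable C4 ketone. Bu4NF then frees the C4 alcohol to give 21; steps 13 and 14 are skipped.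

3. Step 18 (C8 carbinol). What may go wrong: substrate control (hydride approach anti to the axial C8a methyl, from the β face) overriding the catalyst and giving the 8α alcohol. Fallback, setting out from 26 and returning at 29: accept the substrate preference with NaBH4/CeCl3 (MeOH, −78 °C, Luche reduction) to give the 8α allylic alcohol F7, then invert C8 while installing the ester by a Mitsunobu reaction (PPh3, DIAD, 3-methylbutanoic acid, toluene), which gives 29 directly; step 19 is skipped.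

**Further compounds**
F1 | step 10 | 3-[(3S)-1,3-dihydroxy-4-methylpentan-3-yl]-2-methyl-4-{[tri(propan-2-yl)silyl]oxy}cyclohept-2-en-1-ol (C1 and C4 epimers) | OC1CCCC(O[Si](C(C)C)(C(C)C)C(C)C)C([C@@](O)(C(C)C)CCO)=C1C
F2 | step 10 | 3-[(3S)-1,3-dihydroxy-4-methylpentan-3-yl]-2-methyl-4-{[tri(propan-2-yl)silyl]oxy}cyclohept-2-en-1-one | O=C1CCCC(O[Si](C(C)C)(C(C)C)C(C)C)C([C@@](O)(C(C)C)CCO)=C1C
F3 | step 10 | (3S)-3-hydroxy-4-methyl-3-(2-methyl-3-oxo-7-{[tri(propan-2-yl)silyl]oxy}cyclohept-1-en-1-yl)pentyl 4-methylbenzenesulfonate | O=C1CCCC(O[Si](C(C)C)(C(C)C)C(C)C)C([C@@](O)(C(C)C)CCOS(=O)(=O)c2ccc(C)cc2)=C1C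
F4 | step 10 | (3S)-4-methyl-3-(2-methyl-3-oxo-7-{[tri(propan-2-yl)silyl]oxy}cyclohept-1-en-1-yl)-3-[(triethylsilyl)oxy]pentyl 4-methylbenzenesulfonate | O=C1CCCC(O[Si](C(C)C)(C(C)C)C(C)C)C([C@@](O[Si](CC)(CC)CC)(C(C)C)CCOS(=O)(=O)c2ccc(C)cc2)=C1C
F5 | step 10 | (3S,8aS)-8a-methyl-3-(propan-2-yl)-3-[(triethylsilyl)oxy]-4-{[tri(propan-2-yl)silyl]oxy}-1,2,3,5,6,7,8,8a-octahydroazulen-8-one | C1CC(=O)[C@@]2(C)CC[C@](O[Si](CC)(CC)CC)(C(C)C)C2=C(O[Si](C(C)C)(C(C)C)C(C)C)C1
F6 | step 13 | (3S,3aS,4R,8aS)-3-hydroxy-8a-methyl-3-(propan-2-yl)-4-{[tri(propan-2-yl)silyl]oxy}decahydroazulen-8-one | C1CC(=O)[C@@]2(C)CC[C@](O)(C(C)C)[C@@H]2[C@H](O[Si](C(C)C)(C(C)C)C(C)C)C1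
F7 | step 18 | (3S,3aS,4R,8S,8aS)-3,8-dihydroxy-6,8a-dimethyl-3-(propan-2-yl)-1,2,3,3a,4,5,8,8a-octahydroazulen-4-yl 4-[(tert-butyldimethylsilyl)oxy]benzoate | CC1=C[C@H](O)[C@@]2(C)CC[C@](O)(C(C)C)[C@@H]2[C@H](OC(=O)c2ccc(O[Si](C)(C)C(C)(C)C)cc2)C1
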